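The pyranone ring (O1–C2–C3–C4–C4a–C8a) is never cyclised as such: it is grown out of a benzofuran. C3 is delivered as a zinc carbenoid to the enol double bond of a 2-aryl-3-siloxybenzofuran, and the resulting cyclopropa[b]benzofuranyl silyl ether opens at its fusion bond on desilylation, so the five-membered O-heterocycle becomes six-membered ring C, C4 becomes the ketone and C2 receives H with inversion. The step exploits C2, which carries the B-ring aryl group and O1 and therefore takes the carbanion character that directs the cleavage. The C8 side chain, made separately from a chiral lactone, is joined afterwards by Negishi coupling at an 8-bromide.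

Key step: step 8

Remark on the chemistry: the chiral methyl lactone is taken as a commercial building block. Base-induced opening of a cyclopropanolate is taken to proceed with inversion at the protonated carbon, the general course for cyclopropanols. If retention were found instead, the ligand enantiomer that furnishes the mirror image of 10 would be used in step 7. Flavanone numbering is used for the target, and cyclopropa[b]benzofuran numbering (C1 = CH2, C1a = O- and aryl-bearing carbon, C6b = siloxy carbon) for the bicyclic intermediates.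

Step 1
Reactants: 1 2,4-dihydroxybenzaldehyde
Product: 2 2,4-bis(methoxymethoxy)benzaldehyde
Conditions: MOMCl (2.5 equiv), i-Pr2NEt, CH2Cl2, 0 °C to rt
Reagents that add atoms: chloromethyl methyl ether (MOMCl), COCCl
Why: Base-mediated O-alkylation (Williamson-type acetal formation) of both phenols with excess MOMCl should go to completion, the chelated 2-OH reacting last; no stereocenter is formed.

Step 2
Reactants: 2 2,4-bis(methoxymethoxy)benzaldehyde
Product: 3 [2,4-bis(methoxymethoxy)phenyl]methanol
Conditions: NaBH4, MeOH, 0 °C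
Reagents that add atoms: none
Why: Borohydride reduction of the aryl aldehyde to the benzylic alcohol leaves the MOM acetals untouched; no stereocenter.

Step 3
Reactants: 4 methyl 2,4,6-trihydroxybenzoate
Product: 5 methyl 2-hydroxy-4,6-bis(methoxymethoxy)benzoate
Conditions: MOMCl (2.1 equiv), i-Pr2NEt, CH2Cl2, 0 °C
Reagents that add atoms: chloromethyl methyl ether (MOMCl), COCCl
Why: Williamson-type MOM protection should stop at the 4,6-bis-ether because the remaining ortho-OH is held in a hydrogen bond to the ester carbonyl and is the least nucleophilic; no stereocenter.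

Step 4
Reactants: 5 methyl 2-hydroxy-4,6-bis(methoxymethoxy)benzoate
Product: 6 methyl 3-bromo-2-hydroxy-4,6-bis(methoxymethoxy)benzoate
Conditions: NBS, CH2Cl2, −20 to 0 °C
Reagents that add atoms: N-bromosuccinimide, O=C1CCC(=O)N1Br
Why: Electrophilic aromatic bromination should go ortho to the free phenol, at the carbon flanked by OH and one OMOM group, which is less hindered than the carbon between two OMOM groups; this places Br on the future C8.

Step 5
Reactants: 6 methyl 3-bromo-2-hydroxy-4,6-bis(methoxymethoxy)benzoate; 3 [2,4-bis(methoxymethoxy)phenyl]methanol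
Product: 7 methyl 2-{[2,4-bis(methoxymethoxy)phenyl]methoxy}-3-bromo-4,6-bis(methoxymethoxy)benzoate
Conditions: PPh3, DIAD, THF, 0 °C to rt
Reagents that add atoms: none
Why: Mitsunobu etherification joins the acidic chelated phenol to the primary benzylic alcohol under neutral conditions and avoids an unstable electron-rich benzyl halide; no stereocenter.

Step 6
Reactants: 7 methyl 2-{[2,4-bis(methoxymethoxy)phenyl]methoxy}-3-bromo-4,6-bis(methoxymethoxy)benzoate
Product: 9 {[2-(2,4-bis(methoxymethoxy)phenyl)-7-bromo-4,6-bis(methoxymethoxy)-1-benzofuran-3-yl]oxy}(trimethyl)silane, via lithium benzofuran-3-olate 8 (not isolated)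
Conditions: LiN(i-Pr)2 (2.2 equiv), THF, −78 to −40 °C; then Me3SiCl, −78 °C to rt
Reagents that add atoms: chlorotrimethylsilane, C[Si](C)(C)Cl
Why: Lithiation of the benzylic O–CH2 group (acidified by oxygen and aryl, guided by coordination to the ortho-OMOM group and the ester) is followed by 5-exo-trig intramolecular Claisen-type acylation with loss of methoxide, the second equivalent of amide converts the benzofuranone into its aromatic enolate 8, and O-silylation traps it as the silyl enol ether.

Step 7
Reactants: 9 {[2-(2,4-bis(methoxymethoxy)phenyl)-7-bromo-4,6-bis(methoxymethoxy)-1-benzofuran-3-yl]oxy}(trimethyl)silane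
Product: 10 (1aR,6bR)-1a-[2,4-bis(methoxymethoxy)phenyl]-3-bromo-4,6-bis(methoxymethoxy)-6b-[(trimethylsilyl)oxy]-1a,6b-dihydro-1H-cyclopropa[b][1]benzofuran
Conditions: Et2Zn (1.5 equiv), CH2I2 (3 equiv), N-Boc-valylproline methyl ester (0.3 equiv; the enantiomer, L,L or D,D, that leads to the 1aR,6bR series), ethyl methoxyacetate, CH2Cl2, −40 to 0 °C
Reagents that add atoms: diiodomethane, ICI
Why: Simmons–Smith cyclopropanation (Furukawa conditions) of the electron-rich silyl enol ether with a zinc carbenoid modified by the chiral N-Boc dipeptide should add CH2 to one face of the enol double bond, so that C1a and C6b are set together under ligand control (the fusion can only be cis), as is known for aryl silyl enol ethers.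

Step 8
Reactants: 10 (1aR,6bR)-1a-[2,4-bis(methoxymethoxy)phenyl]-3-bromo-4,6-bis(methoxymethoxy)-6b-[(trimethylsilyl)oxy]-1a,6b-dihydro-1H-cyclopropa[b][1]benzofuran
Product: 12 (2S)-2-[2,4-bis(methoxymethoxy)phenyl]-8-bromo-5,7-bis(methoxymethoxy)-2,3-dihydro-4H-chromen-4-one, via potassium cyclopropanolate 11 (not isolated)
Conditions: K2CO3 (0.2 equiv), MeOH–THF, −20 to 0 °C
Reagents that add atoms: none
Why: Methanolysis of the O–Si bond gives cyclopropanolate 11, whose oxyanion pushes out the fusion bond C6b–C1a while methanol protonates C1a from the rear (SE2 with inversion), so C6b becomes the C4 carbonyl, C1 becomes C3 and the five-membered O-heterocycle is enlarged to the six-membered pyranone. The closest known reaction type is the base-induced ring opening of 2-arylcyclopropanols to β-aryl ketones (homoenolate protonolysis), used here in the ring-enlarging sense familiar from Ito–Saegusa openings of bicyclic siloxycyclopropanes. No ring is closed by bond formation: the six-membered ring arises by cleavage of the zero-atom bridge of the 2-oxabicyclo[3.1.0]hexane core. The only new stereocenter, C2, is controlled by C1a of 10: O1, the aryl group and C3 keep their sense and H enters anti to the departing C4, so 1aR should give 2S. The step needs cleavage of the inner C1a–C6b bond and not of C1–C6b, which is secured by the benzylic, O-substituted carbanion character available only at C1a and by the larger strain release. It also needs the product to resist E1cB opening to the chalcone, for which catalytic base, low temperature and a protic medium are chosen.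

Step 9
Reactants: 13 (4S)-4-methyloxolan-2-one
Product: 15 (3S,4S)-4-methyl-3-(3-methylbut-2-en-1-yl)oxolan-2-one, via lithium lactone enolate 14 (not isolated)
Conditions: LiN(i-Pr)2, THF, −78 °C; then prenyl bromide, DMPU, −78 to −40 °C
Reagents that add atoms: 1-bromo-3-methylbut-2-ene (prenyl bromide), CC(C)=CCBr
Why: Alkylation of the lithium lactone enolate with the allylic bromide should occur anti to the C4 methyl group (1,2-induction in the five-membered enolate), giving the trans (3S,4S) lactone.

Step 10
Reactants: 15 (3S,4S)-4-methyl-3-(3-methylbut-2-en-1-yl)oxolan-2-one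
Product: 17 tert-butyldimethylsilyl (2S,3S)-4-{[tert-butyl(dimethyl)silyl]oxy}-3-methyl-2-(3-methylbut-2-en-1-yl)butanoate, via potassium hydroxy carboxylate 16 (not isolated)
Conditions: KOH, MeOH–H2O, rt; evaporation to dryness; then t-BuMe2SiCl (2.5 equiv), imidazole, DMF, rt
Reagents that add atoms: potassium hydroxide, [K+].[OH-]; tert-butyldimethylsilyl chloride, CC(C)(C)[Si](C)(C)Cl
Why: Saponification opens the lactone without touching the stereocenters, and silylation of the dry potassium salt on both carboxylate and alcohol prevents relactonisation.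

Step 11
Reactants: 17 tert-butyldimethylsilyl (2S,3S)-4-{[tert-butyl(dimethyl)silyl]oxy}-3-methyl-2-(3-methylbut-2-en-1-yl)butanoate
Product: 18 (2S,3S)-4-{[tert-butyl(dimethyl)silyl]oxy}-3-methyl-2-(3-methylbut-2-en-1-yl)butan-1-ol
Conditions: LiAlH4, THF, 0 °C
Reagents that add atoms: none
Why: Hydride reduction of the labile silyl ester gives the primary alcohol at 0 °C while the silyl ether survives, and the α-stereocenter is not enolised under hydride conditions.

Step 12
Reactants: 18 (2S,3S)-4-{[tert-butyl(dimethyl)silyl]oxy}-3-methyl-2-(3-methylbut-2-en-1-yl)butan-1-ol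
Product: 19 tert-butyl{[(2S,3S)-3-(iodomethyl)-2,6-dimethylhept-5-en-1-yl]oxy}dimethylsilane
Conditions: I2, PPh3, imidazole, CH2Cl2, 0 °C to rt
Reagents that add atoms: iodine, II
Why: Appel iodination converts the primary alcohol into the iodide by SN2 displacement of the alkoxyphosphonium ion, and the stereocenters lie β and γ to the reacting carbon and are untouched.

Step 13
Reactants: 19 tert-butyl{[(2S,3S)-3-(iodomethyl)-2,6-dimethylhept-5-en-1-yl]oxy}dimethylsilane; 12 (2S)-2-[2,4-bis(methoxymethoxy)phenyl]-8-bromo-5,7-bis(methoxymethoxy)-2,3-dihydro-4H-chromen-4-one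
Product: 21 (2S)-2-[2,4-bis(methoxymethoxy)phenyl]-8-[(2R,3S)-4-{[tert-butyl(dimethyl)silyl]oxy}-3-methyl-2-(3-methylbut-2-en-1-yl)butyl]-5,7-bis(methoxymethoxy)-2,3-dihydro-4H-chromen-4-one, via alkylzinc iodide 20 (not isolated)
Conditions: Zn dust, LiCl, THF, 40 °C; then 12, Pd(OAc)2 (5 mol %), SPhos (10 mol %), THF, 50 °C
Reagents that add atoms: none
Why: Negishi coupling: zinc inserts into the primary C–I bond, and zerovalent palladium bearing the bulky biarylphosphine adds to the hindered electron-rich aryl bromide and couples it with the non-basic alkylzinc under neutral conditions that leave the ketone, the epimerisable C2 and the trisubstituted alkene untouched.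

Step 14
Reactants: 21 (2S)-2-[2,4-bis(methoxymethoxy)phenyl]-8-[(2R,3S)-4-{[tert-butyl(dimethyl)silyl]oxy}-3-methyl-2-(3-methylbut-2-en-1-yl)butyl]-5,7-bis(methoxymethoxy)-2,3-dihydro-4H-chromen-4-one
Product: 22 (2S)-2-(2,4-dihydroxyphenyl)-5,7-dihydroxy-8-[(2R,3S)-4-hydroxy-3-methyl-2-(3-methylbut-2-en-1-yl)butyl]-2,3-dihydro-4H-chromen-4-one (CNP0262638.1)
Conditions: HCl (3 M aq.), MeOH, 40 °C
Reagents that add atoms: none
Why: Acid-catalysed acetal exchange removes the four MOM groups and solvolyses the silyl ether in one operation; the flavanone has no E1cB pathway in acid and the remote trisubstituted alkene should survive these mild conditions.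

Compound list

1 | 2,4-dihydroxybenzaldehyde | O=Cc1ccc(O)cc1O | starting material
2 | 2,4-bis(methoxymethoxy)benzaldehyde | O=Cc1ccc(OCOC)cc1OCOC | intermediate
3 | [2,4-bis(methoxymethoxy)phenyl]methanol | OCc1ccc(OCOC)cc1OCOC | intermediate
4 | methyl 2,4,6-trihydroxybenzoate | COC(=O)c1c(O)cc(O)cc1O | starting material
5 | methyl 2-hydroxy-4,6-bis(methoxymethoxy)benzoate | COC(=O)c1c(O)cc(OCOC)cc1OCOC | intermediate
6 | methyl 3-bromo-2-hydroxy-4,6-bis(methoxymethoxy)benzoate | COC(=O)c1c(O)c(Br)c(OCOC)cc1OCOC | intermediate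
7 | methyl 2-{[2,4-bis(methoxymethoxy)phenyl]methoxy}-3-bromo-4,6-bis(methoxymethoxy)benzoate | COC(=O)c1c(OCc2ccc(OCOC)cc2OCOC)c(Br)c(OCOC)cc1OCOC | intermediate
8 | lithium 2-[2,4-bis(methoxymethoxy)phenyl]-7-bromo-4,6-bis(methoxymethoxy)-1-benzofuran-3-olate | [Li+].[O-]c1c(-c2ccc(OCOC)cc2OCOC)oc2c(Br)c(OCOC)cc(OCOC)c12 | intermediate (not isolated)
9 | {[2-(2,4-bis(methoxymethoxy)phenyl)-7-bromo-4,6-bis(methoxymethoxy)-1-benzofuran-3-yl]oxy}(trimethyl)silane | C[Si](C)(C)Oc1c(-c2ccc(OCOC)cc2OCOC)oc2c(Br)c(OCOC)cc(OCOC)c12 | intermediate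
10 | (1aR,6bR)-1a-[2,4-bis(methoxymethoxy)phenyl]-3-bromo-4,6-bis(methoxymethoxy)-6b-[(trimethylsilyl)oxy]-1a,6b-dihydro-1H-cyclopropa[b][1]benzofuran | O1c2c(Br)c(OCOC)cc(OCOC)c2[C@]3(O[Si](C)(C)C)C[C@]13c4ccc(OCOC)cc4OCOC | intermediate
11 | potassium (1aR,6bR)-1a-[2,4-bis(methoxymethoxy)phenyl]-3-bromo-4,6-bis(methoxymethoxy)-1,1a-dihydro-6bH-cyclopropa[b][1]benzofuran-6b-olate | O1c2c(Br)c(OCOC)cc(OCOC)c2[C@]3([O-])C[C@]13c4ccc(OCOC)cc4OCOC.[K+] | intermediate (not isolated)
12 | (2S)-2-[2,4-bis(methoxymethoxy)phenyl]-8-bromo-5,7-bis(methoxymethoxy)-2,3-dihydro-4H-chromen-4-one | Brc1c(OCOC)cc(OCOC)c2c1O[C@H](c1ccc(OCOC)cc1OCOC)CC2=O | intermediate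
13 | (4S)-4-methyloxolan-2-one | C[C@@H]1COC(=O)C1 | starting material
14 | lithium (4S)-4-methyl-4,5-dihydrofuran-2-olate | C[C@@H]1COC([O-])=C1.[Li+] | intermediate (not isolated)
15 | (3S,4S)-4-methyl-3-(3-methylbut-2-en-1-yl)oxolan-2-one | C[C@@H]1COC(=O)[C@H]1CC=C(C)C | intermediate
16 | potassium (2S,3S)-4-hydroxy-3-methyl-2-(3-methylbut-2-en-1-yl)butanoate | CC(C)=CC[C@H](C(=O)[O-])[C@H](C)CO.[K+] | intermediate (not isolated)
17 | tert-butyldimethylsilyl (2S,3S)-4-{[tert-butyl(dimethyl)silyl]oxy}-3-methyl-2-(3-methylbut-2-en-1-yl)butanoate | CC(C)=CC[C@H](C(=O)O[Si](C)(C)C(C)(C)C)[C@H](C)CO[Si](C)(C)C(C)(C)C | intermediate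
18 | (2S,3S)-4-{[tert-butyl(dimethyl)silyl]oxy}-3-methyl-2-(3-methylbut-2-en-1-yl)butan-1-ol | CC(C)=CC[C@H](CO)[C@H](C)CO[Si](C)(C)C(C)(C)C | intermediate
19 | tert-butyl{[(2S,3S)-3-(iodomethyl)-2,6-dimethylhept-5-en-1-yl]oxy}dimethylsilane | CC(C)=CC[C@H](CI)[C@H](C)CO[Si](C)(C)C(C)(C)C | intermediate
20 | [(2S,3S)-4-{[tert-butyl(dimethyl)silyl]oxy}-3-methyl-2-(3-methylbut-2-en-1-yl)butyl](iodo)zinc | CC(C)=CC[C@H](C[Zn]I)[C@H](C)CO[Si](C)(C)C(C)(C)C | intermediate (not isolated)
21 | (2S)-2-[2,4-bis(methoxymethoxy)phenyl]-8-[(2R,3S)-4-{[tert-butyl(dimethyl)silyl]oxy}-3-methyl-2-(3-methylbut-2-en-1-yl)butyl]-5,7-bis(methoxymethoxy)-2,3-dihydro-4H-chromen-4-one | CC(C)=CC[C@H](Cc1c(OCOC)cc(OCOC)c2c1O[C@H](c1ccc(OCOC)cc1OCOC)CC2=O)[C@H](C)CO[Si](C)(C)C(C)(C)C | intermediate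
22 | (2S)-2-(2,4-dihydroxyphenyl)-5,7-dihydroxy-8-[(2R,3S)-4-hydroxy-3-methyl-2-(3-methylbut-2-en-1-yl)butyl]-2,3-dihydro-4H-chromen-4-one | CC(C)=CC[C@H](Cc1c(O)cc(O)c2c1O[C@H](c1ccc(O)cc1O)CC2=O)[C@H](C)CO | target

Total step count: 14. Longest linear sequence: 8 steps (4 → 5 → 6 → 7 → 9 → 10 → 12 → 21 → 22; steps 3 to 8, 13 and 14).

Steps most likely to fail

Step 7. The carbenoid may discriminate poorly between the two faces of the tetrasubstituted, aryl-flanked enol ether, or methylene transfer to this hindered double bond may be slow. The fallback replaces asymmetric induction by resolution. It sets out from 9: cyclopropanation without a chiral ligand, using the more reactive carbenoid from Et2Zn, CF3CO2H and CH2I2, would give the racemic siloxycyclopropane F1. Ring expansion under the conditions of step 8 would give the racemic bromoflavanone F2. Preparative chromatography on a chiral stationary phase would separate 12 from its (2R)-antipode F3. F3 would be returned to F2 with K2CO3 in MeOH at rt (reversible E1cB opening and oxa-Michael reclosure) and recycled. The route is rejoined at 12.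

Step 8. The oxyanion may break the outer C1–C6b bond so that the ring is not enlarged, or the configuration at C2 may erode through base-induced opening to the chalcone and reclosure. The fallback replaces the polar opening by a radical 1,2-acyl shift. It sets out from 7: cyclisation as in step 6 to enolate 8 and C-alkylation with CH2I2 in THF–HMPA would give the racemic 2-(iodomethyl)benzofuranone F4. Treatment with Bu3SnH (slow addition) and AIBN in benzene at 80 °C should effect a Dowd–Beckwith ring expansion: 3-exo attack of the primary radical on the ketone, β-scission to the benzylic α-oxy radical at C2 and hydrogen transfer. The primary C–I bond is expected to react far faster with the stannyl radical than the aryl bromide. This gives the racemic bromoflavanone F2, which would be resolved as described under step 7, and the route is rejoined at 12.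

Step 6. Deprotonation may take place on the arenes between two OMOM groups instead of at the benzylic ether, or the lithiated ether may rearrange by 1,2-aryl shift before it acylates. The fallback uses an ester-stabilised carbanion and a Dieckmann condensation. It sets out from 6 and commercial methyl (2,4-dihydroxyphenyl)acetate. MOM protection of the latter would give methyl [2,4-bis(methoxymethoxy)phenyl]acetate F5. Enolisation with LiN(SiMe3)2 and bromination with NBS would give the α-bromo ester F6. O-Alkylation of 6 with F6 (K2CO3, DMF) would give the diester F7. KOt-Bu in THF should close the ring by Dieckmann condensation to the β-keto ester F8. Krapcho dealkoxycarbonylation (LiCl, DMF, 120 °C) would release enolate 8, which is silylated with Me3SiCl as in step 6, so the route is rejoined at 8 and continues to 9.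

Further compounds

F1 | step 7 | racemic 1a-[2,4-bis(methoxymethoxy)phenyl]-3-bromo-4,6-bis(methoxymethoxy)-6b-[(trimethylsilyl)oxy]-1a,6b-dihydro-1H-cyclopropa[b][1]benzofuran | C[Si](C)(C)OC12CC1(Oc3c(Br)c(OCOC)cc(OCOC)c23)c4ccc(OCOC)cc4OCOC
F2 | step 7 | racemic 2-[2,4-bis(methoxymethoxy)phenyl]-8-bromo-5,7-bis(methoxymethoxy)-2,3-dihydro-4H-chromen-4-one | O=C1CC(c2ccc(OCOC)cc2OCOC)Oc2c(Br)c(OCOC)cc(OCOC)c12
F3 | step 7 | (2R)-2-[2,4-bis(methoxymethoxy)phenyl]-8-bromo-5,7-bis(methoxymethoxy)-2,3-dihydro-4H-chromen-4-one | Brc1c(OCOC)cc(OCOC)c2c1O[C@@H](c1ccc(OCOC)cc1OCOC)CC2=O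
F4 | step 8 | racemic 2-[2,4-bis(methoxymethoxy)phenyl]-7-bromo-2-(iodomethyl)-4,6-bis(methoxymethoxy)-1-benzofuran-3(2H)-one | ICC1(c2ccc(OCOC)cc2OCOC)Oc2c(Br)c(OCOC)cc(OCOC)c2C1=O
F5 | step 6 | methyl [2,4-bis(methoxymethoxy)phenyl]acetate | COC(=O)Cc1ccc(OCOC)cc1OCOC
F6 | step 6 | racemic methyl bromo[2,4-bis(methoxymethoxy)phenyl]acetate | COC(=O)C(Br)c1ccc(OCOC)cc1OCOC
F7 | step 6 | racemic methyl 2-{1-[2,4-bis(methoxymethoxy)phenyl]-2-methoxy-2-oxoethoxy}-3-bromo-4,6-bis(methoxymethoxy)benzoate | COC(=O)c1c(OC(C(=O)OC)c2ccc(OCOC)cc2OCOC)c(Br)c(OCOC)cc1OCOC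
F8 | step 6 | racemic methyl 2-[2,4-bis(methoxymethoxy)phenyl]-7-bromo-4,6-bis(methoxymethoxy)-3-oxo-2,3-dihydro-1-benzofuran-2-carboxylate | COC(=O)C1(c2ccc(OCOC)cc2OCOC)Oc2c(Br)c(OCOC)cc(OCOC)c2C1=O
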